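**Strategy.** The labdane is cut in ring A: after adding a C1=C2 double bond and a C6 carbonyl in the retrosynthetic sense, the bonds C3–C4 and C5–C10 are those of an intramolecular Diels–Alder reaction. The precursor is an acyclic trienone in which the gem-dimethyl carbon C4 is the β-carbon of an enone (C4=C5–C6=O), the quaternary C10 is the methyl-bearing end of a Z-diene (C10=C1–C2=C3), and C6–C9 is the tether that becomes ring B. One cycloaddition makes both rings and relays C9 (set with an auxiliary) to C10; the C6 ketone then lets C5 be equilibrated to the trans fusion and is converted into the C7=C8 enoate. C13 comes from (S)-citronellol.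

Key step: step 11

Remark: labdane numbering (C1–C20) is used for all intermediates; compounds 17 and 19–24 are carried as C8 epimers, which is without consequence because C8 becomes trigonal in step 14.

**Step 1**
Reactants: 1 but-2-yn-1-ol
Product: 2 (Z)-3-iodobut-2-en-1-ol
Conditions: NaAlH2(OCH2CH2OMe)2, THF, 0 °C → rt; then I2, THF, −78 → 0 °C
Reagents that add atoms: iodine, II
Why: Hydroxyl-directed anti-hydroalumination of the propargylic alkoxide places aluminium at C3 cis to the CH2O group, and iodinolysis of the C–Al bond with retention should give the Z-iodide (trans-hydroalumination–iodination).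

**Step 2**
Reactants: 2 (Z)-3-iodobut-2-en-1-ol
Product: 3 (Z)-3-iodobut-2-enal
Conditions: MnO2, CH2Cl2, rt, dark
Reagents that add atoms: none
Why: Activated MnO2 oxidises the allylic alcohol under neutral conditions that leave the vinyl iodide and its geometry untouched (allylic oxidation).

**Step 3**
Reactants: 3 (Z)-3-iodobut-2-enal
Product: 4 (3Z)-4-iodopenta-1,3-diene
Conditions: Ph3PCH3Br, KN(SiMe3)2, THF, −78 → 0 °C; product kept as a cold ethereal solution
Reagents that add atoms: methyltriphenylphosphonium bromide, C[P+](c1ccccc1)(c1ccccc1)c1ccccc1.[Br-]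
Why: Wittig methylenation of the aldehyde by the unstabilised ylide is fast at low temperature and does not touch the trisubstituted iodoalkene, so the Z geometry is kept.

**Step 4**
Reactants: 5 (S)-citronellol
Product: 6 tert-butyl{[(3S)-3,7-dimethyloct-6-en-1-yl]oxy}dimethylsilane
Conditions: TBSCl, imidazole, CH2Cl2, rt
Reagents that add atoms: tert-butyldimethylsilyl chloride, CC(C)(C)[Si](C)(C)Cl
Why: Silyl ether formation at the primary alcohol gives a group that survives the organometallic and basic steps ahead; C13 comes unchanged from the chiral pool.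

**Step 5**
Reactants: 6 citronellyl silyl ether; 7 acrylic acid
Product: 8 (2E,6S)-8-[(tert-butyldimethylsilyl)oxy]-6-methyloct-2-enoic acid
Conditions: 7 (3 equiv), second-generation Grubbs catalyst RuCl2(H2IMes)(PCy3)(=CHPh) (5 mol %), CH2Cl2, 40 °C
Reagents that add atoms: none
Why: Olefin cross-metathesis of the isopropylidene terminus with the electron-poor acrylic partner is driven by loss of isobutene and should give the conjugated E-acid, whose β-carbon is C9.

**Step 6**
Reactants: 8 enoic acid; 9 4-benzyl-1,3-oxazolidin-2-one (enantiomer chosen for the C9 configuration of 14)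
Product: 11 4-benzyl-3-{(2E,6S)-8-[(tert-butyldimethylsilyl)oxy]-6-methyloct-2-enoyl}-1,3-oxazolidin-2-one, via mixed pivalic anhydride 10 (not isolated)
Conditions: t-BuCOCl, Et3N, THF, −20 °C; then LiCl, 9, rt
Reagents that add atoms: none
Why: The oxazolidinone, activated by LiCl and Et3N, attacks the mixed anhydride at the less hindered enoyl carbonyl only (N-acylation through a mixed anhydride).

**Step 7**
Reactants: 11 enoyl imide; 4 (3Z)-4-iodopenta-1,3-diene
Product: 14 4-benzyl-3-[(3S,4Z)-3-{(3S)-5-[(tert-butyldimethylsilyl)oxy]-3-methylpentyl}-4-methylhepta-4,6-dienoyl]-1,3-oxazolidin-2-one, via dienyllithium 12 (not isolated), via dienylmagnesium bromide 13 (not isolated)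
Conditions: 4 (2 equiv), t-BuLi (4 equiv), Et2O, −78 °C; MgBr2·OEt2; CuBr·SMe2, THF–Me2S, −78 °C; then 11, −78 → −20 °C; aq. NH4Cl
Reagents that add atoms: none
Why: Iodine–lithium exchange and transmetalation keep the alkene geometry, and the alkenylcopper reagent adds to the magnesium-chelated syn-s-cis enoyl imide on the face opposite the benzyl group, which sets C9 (auxiliary-controlled copper-mediated conjugate addition).

**Step 8**
Reactants: 14 conjugate adduct
Product: 15 methyl (3S,4Z)-3-{(3S)-5-[(tert-butyldimethylsilyl)oxy]-3-methylpentyl}-4-methylhepta-4,6-dienoate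
Conditions: NaOMe (1.1 equiv), MeOH–THF, 0 °C
Reagents that add atoms: sodium methoxide, C[O-].[Na+]
Why: Methoxide attacks the unhindered exocyclic imide carbonyl and releases the recoverable auxiliary (transesterification); C9 carries no acidic hydrogen and is untouched.

**Step 9**
Reactants: 15 methyl ester; 16 2-bromo-N-methoxy-N-methylacetamide
Product: 17 methyl (3S,4Z)-3-{(3S)-5-[(tert-butyldimethylsilyl)oxy]-3-methylpentyl}-2-{2-[methoxy(methyl)amino]-2-oxoethyl}-4-methylhepta-4,6-dienoate (C8 epimers)
Conditions: LiN(iPr)2, THF, −78 °C; then 16, DMPU, −78 → −30 °C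
Reagents that add atoms: none
Why: The ester enolate is alkylated at C8 by the reactive α-bromo amide (enolate SN2 alkylation), which brings in C7 and C6; the new C8 centre need not be controlled.

**Step 10**
Reactants: 17 ester amide; 18 (2-methylprop-1-en-1-yl)magnesium bromide
Product: 19 methyl (3S,4Z)-3-{(3S)-5-[(tert-butyldimethylsilyl)oxy]-3-methylpentyl}-4-methyl-2-(4-methyl-2-oxopent-3-en-1-yl)hepta-4,6-dienoate (C8 epimers)
Conditions: 18 (1.3 equiv), THF, −20 → 0 °C; aq. NH4Cl
Reagents that add atoms: none
Why: The Grignard reagent adds once to the N-methoxy-N-methylamide through a stable magnesium chelate that collapses to the β,β-dimethyl enone only on work-up, while the doubly branched methyl ester should react more slowly (ketone synthesis from an N-methoxy-N-methylamide).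

**Step 11**
Reactants: 19 trienone
Product: 20 methyl (13S)-15-[(tert-butyldimethylsilyl)oxy]-6-oxo-5β-labd-1-en-17-oate (cis-fused octalone)
Conditions: Me2AlCl (0.5 equiv), CH2Cl2, −78 → 0 °C
Reagents that add atoms: none
Why: Coordination of Me2AlCl to the C6 ketone lowers the LUMO of the β,β-dimethyl enone, so that the unsubstituted diene terminus C3 attacks the β-carbon C4 while C5 closes onto the methyl-bearing terminus C10 in a concerted but asynchronous intramolecular Diels–Alder reaction; the closest known reaction type is the Lewis-acid-promoted cycloaddition of 1,7,9-decatrien-3-ones that carry a Z-diene. Ring A is the cyclohexene closed by the [4+2] cycloaddition itself, and ring B is closed at the same time by the four-atom tether C6–C9, which a Z-diene can fold only in the exo (anti) chair-like arrangement that leads to the cis-fused octalone. C10 is controlled by C9 through 1,3-allylic strain: H9 must lie in the diene plane facing H2, so the tether carbon C8 and the C11 side chain sit on opposite faces and the dienophile adds anti to the side chain, which places the C10 methyl cis to the side chain and trans to H9 as in the target. C5 is formed cis to the C10 methyl because the addition is suprafacial on both partners and only the exo tether is accessible; this centre is left to be corrected in step 12. The step needs facial selectivity (from the allylic strain of the Z-diene) and a single regiochemistry (from the tether and the matched polarisation of C4 and C3), and it must outrun a [1,5]-hydrogen shift of the Z-diene, which the low temperature allowed by the Lewis acid should ensure.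

**Step 12**
Reactants: 20 cis-fused octalone
Product: 22 methyl (13S)-15-[(tert-butyldimethylsilyl)oxy]-6-oxolabdan-17-oate (trans-fused 5α-H), via cis-fused saturated ketone 21 (not isolated)
Conditions: H2 (1 atm), Pd/C, EtOAc, rt; filtered and concentrated; then NaOMe (0.3 equiv), MeOH, 40 °C
Reagents that add atoms: none
Why: Catalytic hydrogenation removes only the cis-disubstituted C1=C2 bond, and reversible enolisation of the C6 ketone then epimerises C5 (and C8) to the trans-fused decalone, which is expected to be favoured because a cis-fused chair–chair form can keep the C9 side chain equatorial only by pushing the 4α-methyl under ring B (base epimerisation α to a ketone).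

**Step 13**
Reactants: 22 trans-fused keto ester
Product: 23 methyl (13S)-15-[(tert-butyldimethylsilyl)oxy]-6-[(trifluoromethylsulfonyl)oxy]labd-6-en-17-oate
Conditions: KN(SiMe3)2, THF, −78 °C; then PhNTf2, −78 → 0 °C
Reagents that add atoms: N-phenylbis(trifluoromethanesulfonimide), FC(F)(F)S(=O)(=O)N(c1ccccc1)S(=O)(=O)C(F)(F)F
Why: At −78 °C the hindered amide base removes a proton from the C7 methylene and not from the C5 methine, which is flanked by two quaternary carbons, and O-sulfonylation of this enolate fixes the C6=C7 enol triflate without epimerising C5 (kinetic enol triflate formation).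

**Step 14**
Reactants: 23 enol triflate
Product: 25 methyl (13S)-15-[(tert-butyldimethylsilyl)oxy]labd-7-en-17-oate, via labd-6-ene ester 24 (not isolated)
Conditions: Pd(OAc)2 (5 mol %), PPh3, HCO2H, Bu3N, DMF, 60 °C; then DBU, 60 °C
Reagents that add atoms: none
Why: Zerovalent palladium formed in the flask inserts into the vinyl C–OTf bond and formate delivers hydride to give the C6=C7 olefin (palladium-catalysed formate reduction of a vinyl triflate), and DBU then moves this β,γ-double bond into conjugation through the ester dienolate, protonated at C6; H9 is not acidic, so the C8=C9 isomer should not form.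

**Step 15**
Reactants: 25 conjugated methyl ester
Product: 27 (13S)-15-hydroxylabd-7-en-17-oic acid, via silyl ether acid 26 (not isolated)
Conditions: LiOH, THF–MeOH–H2O, 60 °C; then aq. HCl to pH 1, rt
Reagents that add atoms: lithium hydroxide, [Li+].[OH-]
Why: Hydroxide cleaves the hindered conjugated methyl ester (saponification) and the acidification removes the primary silyl ether; the trisubstituted enoate and all stereocentres are stable to both.

**Step 16**
Reactants: 27 hydroxy acid
Product: 28 (13S)-15-acetoxylabd-7-en-17-oic acid (target)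
Conditions: Ac2O, pyridine, DMAP (cat.), CH2Cl2, rt; then H2O–THF, NaHCO3; acidify to pH 3
Reagents that add atoms: acetic anhydride, CC(=O)OC(C)=O
Why: Acetic anhydride with pyridine and DMAP acetylates the primary alcohol (O-acylation), and any mixed anhydride formed at the hindered acid is hydrolysed back during the aqueous bicarbonate work-up.

**Compound list**

1 | but-2-yn-1-ol | CC#CCO | starting material
2 | (Z)-3-iodobut-2-en-1-ol | C/C(I)=C/CO | intermediate
3 | (Z)-3-iodobut-2-enal | C/C(I)=C/C=O | intermediate
4 | (3Z)-4-iodopenta-1,3-diene | C/C(I)=C/C=C | intermediate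
5 | (S)-citronellol, (3S)-3,7-dimethyloct-6-en-1-ol | OCC[C@@H](C)CCC=C(C)C | starting material
6 | tert-butyl{[(3S)-3,7-dimethyloct-6-en-1-yl]oxy}dimethylsilane | CC(C)(C)[Si](C)(C)OCC[C@@H](C)CCC=C(C)C | intermediate
7 | acrylic acid | C=CC(=O)O | starting material
8 | (2E,6S)-8-[(tert-butyldimethylsilyl)oxy]-6-methyloct-2-enoic acid | CC(C)(C)[Si](C)(C)OCC[C@@H](C)CC/C=C/C(=O)O | intermediate
9 | 4-benzyl-1,3-oxazolidin-2-one (one enantiomer; the structures of 9, 11, 14 and F7–F9 do not show the hand of the auxiliary) | O=C1NC(Cc2ccccc2)CO1 | starting material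
10 | mixed anhydride of 8 with pivalic acid | CC(C)(C)[Si](C)(C)OCC[C@@H](C)CC/C=C/C(=O)OC(=O)C(C)(C)C | intermediate (not isolated)
11 | 4-benzyl-3-{(2E,6S)-8-[(tert-butyldimethylsilyl)oxy]-6-methyloct-2-enoyl}-1,3-oxazolidin-2-one | CC(C)(C)[Si](C)(C)OCC[C@@H](C)CC/C=C/C(=O)N1C(Cc2ccccc2)COC1=O | intermediate
12 | (2E)-penta-2,4-dien-2-yllithium (lithium cis to the vinyl group, geometry of 4 retained) | [Li]/C(C)=C\C=C | intermediate (not isolated)
13 | (2Z)-penta-2,4-dien-2-ylmagnesium bromide (magnesium cis to the vinyl group) | Br[Mg]/C(C)=C\C=C | intermediate (not isolated)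
14 | 4-benzyl-3-[(3S,4Z)-3-{(3S)-5-[(tert-butyldimethylsilyl)oxy]-3-methylpentyl}-4-methylhepta-4,6-dienoyl]-1,3-oxazolidin-2-one | CC(C)(C)[Si](C)(C)OCC[C@@H](C)CC[C@H](/C(C)=C\C=C)CC(=O)N1C(Cc2ccccc2)COC1=O | intermediate
15 | methyl (3S,4Z)-3-{(3S)-5-[(tert-butyldimethylsilyl)oxy]-3-methylpentyl}-4-methylhepta-4,6-dienoate | CC(C)(C)[Si](C)(C)OCC[C@@H](C)CC[C@H](/C(C)=C\C=C)CC(=O)OC | intermediate
16 | 2-bromo-N-methoxy-N-methylacetamide | CON(C)C(=O)CBr | starting material
17 | methyl (3S,4Z)-3-{(3S)-5-[(tert-butyldimethylsilyl)oxy]-3-methylpentyl}-2-{2-[methoxy(methyl)amino]-2-oxoethyl}-4-methylhepta-4,6-dienoate (C8 epimers) | CC(C)(C)[Si](C)(C)OCC[C@@H](C)CC[C@H](/C(C)=C\C=C)C(CC(=O)N(C)OC)C(=O)OC | intermediate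
18 | (2-methylprop-1-en-1-yl)magnesium bromide | CC(C)=C[Mg]Br | starting material
19 | methyl (3S,4Z)-3-{(3S)-5-[(tert-butyldimethylsilyl)oxy]-3-methylpentyl}-4-methyl-2-(4-methyl-2-oxopent-3-en-1-yl)hepta-4,6-dienoate (C8 epimers) | CC(C)(C)[Si](C)(C)OCC[C@@H](C)CC[C@H](/C(C)=C\C=C)C(CC(=O)C=C(C)C)C(=O)OC | intermediate
20 | methyl (13S)-15-[(tert-butyldimethylsilyl)oxy]-6-oxo-5β-labd-1-en-17-oate (cis-fused: 5β-H cis to the 10β-methyl; 9α-H; C8 epimers) | CC(C)(C)[Si](C)(C)OCC[C@@H](C)CC[C@H]1C(C(=O)OC)CC(=O)[C@@H]2C(C)(C)CC=C[C@]12C | intermediate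
21 | methyl (13S)-15-[(tert-butyldimethylsilyl)oxy]-6-oxo-5β-labdan-17-oate (cis-fused; C8 epimers) | CC(C)(C)[Si](C)(C)OCC[C@@H](C)CC[C@H]1C(C(=O)OC)CC(=O)[C@@H]2C(C)(C)CCC[C@]12C | intermediate (not isolated)
22 | methyl (13S)-15-[(tert-butyldimethylsilyl)oxy]-6-oxolabdan-17-oate (trans-fused: 5α-H, 9α-H, 10β-methyl; C8 epimers) | CC(C)(C)[Si](C)(C)OCC[C@@H](C)CC[C@H]1C(C(=O)OC)CC(=O)[C@H]2C(C)(C)CCC[C@]12C | intermediate
23 | methyl (13S)-15-[(tert-butyldimethylsilyl)oxy]-6-[(trifluoromethylsulfonyl)oxy]labd-6-en-17-oate (C8 epimers) | CC(C)(C)[Si](C)(C)OCC[C@@H](C)CC[C@H]1C(C(=O)OC)C=C(OS(=O)(=O)C(F)(F)F)[C@H]2C(C)(C)CCC[C@]12C | intermediate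
24 | methyl (13S)-15-[(tert-butyldimethylsilyl)oxy]labd-6-en-17-oate (C8 epimers) | CC(C)(C)[Si](C)(C)OCC[C@@H](C)CC[C@H]1C(C(=O)OC)C=C[C@H]2C(C)(C)CCC[C@]12C | intermediate (not isolated)
25 | methyl (13S)-15-[(tert-butyldimethylsilyl)oxy]labd-7-en-17-oate | CC(C)(C)[Si](C)(C)OCC[C@@H](C)CC[C@H]1C(C(=O)OC)=CC[C@H]2C(C)(C)CCC[C@]12C | intermediate
26 | (13S)-15-[(tert-butyldimethylsilyl)oxy]labd-7-en-17-oic acid | CC(C)(C)[Si](C)(C)OCC[C@@H](C)CC[C@H]1C(C(=O)O)=CC[C@H]2C(C)(C)CCC[C@]12C | intermediate (not isolated)
27 | (13S)-15-hydroxylabd-7-en-17-oic acid | OCC[C@@H](C)CC[C@H]1C(C(=O)O)=CC[C@H]2C(C)(C)CCC[C@]12C | intermediate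
28 | (13S)-15-acetoxylabd-7-en-17-oic acid, (1R,4aS,8aS)-1-[(3S)-5-acetoxy-3-methylpentyl]-5,5,8a-trimethyl-1,4,4a,5,6,7,8,8a-octahydronaphthalene-2-carboxylic acid | CC(=O)OCC[C@@H](C)CC[C@H]1C(C(=O)O)=CC[C@H]2C(C)(C)CCC[C@]12C | target

**Totals.** Total step count: 16. Longest linear sequence: 13 steps (5 → 28 through steps 4–16; the branch 1 → 4 joins at step 7 and is equally long).

**Steps most likely to fail**

Step 11 (key cycloaddition). The cycloaddition of the β,β-disubstituted enone onto the fully substituted diene terminus may be slower than Lewis-acid-induced oligomerisation of the diene, or than a [1,5]-hydrogen shift of the Z-diene on warming. The fallback uses a cationic dienophile instead of a Lewis-acid-complexed one. It sets out from 19: 1,2-bis(trimethylsilyloxy)ethane and catalytic TMSOTf in CH2Cl2 at −78 °C would convert the enone into the ethylene ketal of trienone 19 F1. Under the same acid this ketal should ionise to a dioxolenium-substituted allyl cation and close stepwise (C3 to C4, then C5 to C10) at low temperature to the ethylene ketal of adduct 20 F2, under the same Z-diene constraints. Mild hydrolysis (PPTS, wet acetone, 40 °C) would return to 20.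

Step 12 (ring-fusion epimerisation). The equilibration at C5 may stop at a mixture of ring-fusion epimers, because the interaction between the 4α-methyl group and the C6 carbonyl erodes the trans preference. The fallback sets C5 by reagent approach instead of equilibration. It sets out from 21 (hydrogenation alone): Tf2O and 2,6-di-tert-butyl-4-methylpyridine in CH2Cl2 should give the more substituted C5=C6 enol triflate F3, which erases C5. Reduction with Pd(OAc)2, PPh3, HCO2H and Bu3N would give the labd-5-ene ester F4. Hydroboration (BH3·THF, then NaBO3) should add from the α face, away from the two β-methyl groups on C4 and C10, with boron at C6, and give the 5α-H 6α-alcohol F5. Oxidation with Dess–Martin periodinane would come back to 22 without exposing the ketone to base.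

Step 7 (conjugate addition). The dienylcopper reagent may be lost before transfer, through decomposition, Z/E erosion or attack at the imide carbonyl, giving low conversion or a mixture. The fallback builds the diene after the conjugate addition. It sets out from 11, with 2 as the alkenyl source: 2 is protected (4-methoxybenzyl trichloroacetimidate, cat. TfOH) as the 4-methoxybenzyl ether of iodo alcohol 2 F6. Its lithium reagent (t-BuLi), transmetalated as in step 7, should add to 11 to give the (Z)-alkenyl ether adduct F7. DDQ would remove the 4-methoxybenzyl group to give the allylic alcohol F8, MnO2 would give the Z-enal F9, and Wittig methylenation (Ph3PCH3Br, KN(SiMe3)2) would come back to 14.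

**Further compounds**

F1 | step 11 | ethylene ketal of trienone 19 (2-(2-methylprop-1-en-1-yl)-1,3-dioxolane in place of the C6 ketone; C8 epimers) | CC(C)(C)[Si](C)(C)OCC[C@@H](C)CC[C@H](/C(C)=C\C=C)C(CC1(C=C(C)C)OCCO1)C(=O)OC
F2 | step 11 | ethylene ketal of adduct 20 (6,6-ethylenedioxy, cis-fused, C8 epimers) | CC(C)(C)[Si](C)(C)OCC[C@@H](C)CC[C@H]1C(C(=O)OC)CC3(OCCO3)[C@@H]2C(C)(C)CC=C[C@]12C
F3 | step 12 | methyl (13S)-15-[(tert-butyldimethylsilyl)oxy]-6-[(trifluoromethylsulfonyl)oxy]labd-5-en-17-oate (C8 epimers) | CC(C)(C)[Si](C)(C)OCC[C@@H](C)CC[C@H]1C(C(=O)OC)CC(OS(=O)(=O)C(F)(F)F)=C2C(C)(C)CCC[C@]12C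
F4 | step 12 | methyl (13S)-15-[(tert-butyldimethylsilyl)oxy]labd-5-en-17-oate (C8 epimers) | CC(C)(C)[Si](C)(C)OCC[C@@H](C)CC[C@H]1C(C(=O)OC)CC=C2C(C)(C)CCC[C@]12C
F5 | step 12 | methyl (13S)-15-[(tert-butyldimethylsilyl)oxy]-6α-hydroxylabdan-17-oate (5α-H; C8 epimers) | CC(C)(C)[Si](C)(C)OCC[C@@H](C)CC[C@H]1C(C(=O)OC)C[C@H](O)[C@H]2C(C)(C)CCC[C@]12C
F6 | step 7 | 1-({[(2Z)-3-iodobut-2-en-1-yl]oxy}methyl)-4-methoxybenzene | C/C(I)=C/COCc1ccc(OC)cc1
F7 | step 7 | 4-benzyl-3-[(3S,4Z)-3-{(3S)-5-[(tert-butyldimethylsilyl)oxy]-3-methylpentyl}-6-[(4-methoxybenzyl)oxy]-4-methylhex-4-enoyl]-1,3-oxazolidin-2-one | CC(C)(C)[Si](C)(C)OCC[C@@H](C)CC[C@H](/C(C)=C\COCc1ccc(OC)cc1)CC(=O)N1C(Cc2ccccc2)COC1=O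
F8 | step 7 | 4-benzyl-3-[(3S,4Z)-3-{(3S)-5-[(tert-butyldimethylsilyl)oxy]-3-methylpentyl}-6-hydroxy-4-methylhex-4-enoyl]-1,3-oxazolidin-2-one | CC(C)(C)[Si](C)(C)OCC[C@@H](C)CC[C@H](/C(C)=C\CO)CC(=O)N1C(Cc2ccccc2)COC1=O
F9 | step 7 | 4-benzyl-3-[(3S,4Z)-3-{(3S)-5-[(tert-butyldimethylsilyl)oxy]-3-methylpentyl}-4-methyl-6-oxohex-4-enoyl]-1,3-oxazolidin-2-one | CC(C)(C)[Si](C)(C)OCC[C@@H](C)CC[C@H](/C(C)=C\C=O)CC(=O)N1C(Cc2ccccc2)COC1=O
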